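**Retrosynthetic overview**
1. Target ⇒ desilylation, then ligand-controlled Re-face methyl addition (creates the 6S carbinol) ⇒ ring-bearing (2E,4E)-dienone.
2. Key disconnection at C4–C5 of the chain: crossed aldol addition of the kinetic lithium enolate of 6-methylhept-5-en-2-one to a ring-bearing (E)-enal, then dehydration.
3. Enal ⇒ Horner-Wadsworth-Emmons homologation and redox adjustment of the ring methyl ketone ⇒ Weinreb amide ⇒ ethyl ester.
4. cis-Bromohydrin (Br, OH and side chain on one face, so anti addition to an alkene cannot give it) ⇒ methyl addition anti to the equatorial bromide of a 2-bromocyclohexanone ⇒ bromohydrin ⇒ epoxide ⇒ bromolactone ⇒ (S)-cyclohex-3-ene-1-carboxylic acid.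
5. Rings: the cyclohexane is bought with the acid and never broken. A γ-lactone (step 1) and then an oxirane (step 2) are built on it only as stereochemical relays and are opened in steps 2 and 3.

Assumption: the SMILES is read literally (ring 1S,3S,4R with Br, OH and chain all cis; 6S carbinol; 2E,4E diene), and the chiral ligand of step 15 is bought or made separately and not counted.

**Step 1**
Reactants: 1 (S)-cyclohex-3-ene-1-carboxylic acid
Product: 2 (1S,4S,5S)-4-bromo-6-oxabicyclo[3.2.1]octan-7-one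
Conditions: NBS, CH2Cl2, 0 to 23 °C
Reagents that add atoms: N-bromosuccinimide, O=C1CCC(=O)N1Br
Why: Bromolactonisation, in which the carboxyl group can only reach its own ring face and opens the bromonium ion anti, which sets C–O cis and C–Br trans to the carboxyl carbon.

**Step 2**
Reactants: 2 (1S,4S,5S)-4-bromo-6-oxabicyclo[3.2.1]octan-7-one
Product: 4 ethyl (1S,3S,6R)-7-oxabicyclo[4.1.0]heptane-3-carboxylate, via sodium bromo alkoxide 3 (not isolated)
Conditions: NaOEt, EtOH, 0 to 23 °C
Reagents that add atoms: sodium ethoxide, [Na+].[O-]CC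
Why: Ethanolysis of the lactone frees an alkoxide trans-diaxial to bromide, and intramolecular Williamson (SN2) closure gives only the epoxide cis to the ester.

**Step 3**
Reactants: 4 ethyl (1S,3S,6R)-7-oxabicyclo[4.1.0]heptane-3-carboxylate
Product: 5 ethyl (1S,3R,4R)-3-bromo-4-hydroxycyclohexane-1-carboxylate
Conditions: LiBr, AcOH, THF, 23 °C
Reagents that add atoms: lithium bromide, [Li+].[Br-]
Why: Acid-assisted SN2 epoxide opening under the Fürst-Plattner rule, in which bromide attacks C3 from the face opposite the ester to give the trans-diaxial bromohydrin with the oxygen at C4.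

**Step 4**
Reactants: 5 ethyl (1S,3R,4R)-3-bromo-4-hydroxycyclohexane-1-carboxylate
Product: 6 ethyl (1S,3R)-3-bromo-4-oxocyclohexane-1-carboxylate (Br axial, trans to the ester)
Conditions: Dess-Martin periodinane, CH2Cl2, 0 to 23 °C
Reagents that add atoms: none
Why: Dess-Martin oxidation is neutral enough to turn the halohydrin into the α-bromoketone without loss of HBr or change at C1.

**Step 5**
Reactants: 6 ethyl (1S,3R)-3-bromo-4-oxocyclohexane-1-carboxylate
Product: 7 ethyl (1S,3S)-3-bromo-4-oxocyclohexane-1-carboxylate (Br equatorial, cis to the ester)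
Conditions: LiBr (1 equiv), DMF, 23 °C; SiO2 separation, recovered 6 resubmitted
Reagents that add atoms: lithium bromide, [Li+].[Br-]
Why: Degenerate Finkelstein-type SN2 exchange at the α-keto carbon inverts only C3, so the axial bromide equilibrates with the more polar equatorial one (about 2:1 in DMF) without touching C1 and without the bromine migration that HBr would cause.

**Step 6**
Reactants: 7 ethyl (1S,3S)-3-bromo-4-oxocyclohexane-1-carboxylate
Product: 8 ethyl (1S,3S,4R)-3-bromo-4-hydroxy-4-methylcyclohexane-1-carboxylate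
Conditions: MeMgBr, CeCl3, THF, −78 °C, cold quench
Reagents that add atoms: methylmagnesium bromide, C[Mg]Br
Why: Non-basic organocerium 1,2-addition, in which methyl enters on the equatorial trajectory and ends trans to bromine (the classical result for 2-halocyclohexanones), which sets the axial 4R alcohol cis to Br and leaves the ester untouched.

**Step 7**
Reactants: 8 ethyl (1S,3S,4R)-3-bromo-4-hydroxy-4-methylcyclohexane-1-carboxylate
Product: 9 ethyl (1S,3S,4R)-3-bromo-4-methyl-4-(triethylsilyloxy)cyclohexane-1-carboxylate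
Conditions: Et3SiOTf, 2,6-lutidine, CH2Cl2, 0 °C
Reagents that add atoms: triethylsilyl trifluoromethanesulfonate, CC[Si](CC)(CC)OS(=O)(=O)C(F)(F)F
Why: Silyl triflate silylation caps the hindered tertiary alcohol, so no alkoxide next to the bromide (ring-contraction risk) can form in the basic steps that follow.

**Step 8**
Reactants: 9 ethyl (1S,3S,4R)-3-bromo-4-methyl-4-(triethylsilyloxy)cyclohexane-1-carboxylate
Product: 10 (1S,3S,4R)-3-bromo-N-methoxy-N,4-dimethyl-4-(triethylsilyloxy)cyclohexane-1-carboxamide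
Conditions: MeNH(OMe)·HCl, iPrMgCl, THF, −20 to 0 °C
Reagents that add atoms: N,O-dimethylhydroxylamine hydrochloride, CNOC.Cl
Why: Magnesium-amide aminolysis of the ester gives the Weinreb amide at low temperature without epimerising C1 or touching the hindered equatorial bromide.

**Step 9**
Reactants: 10 (1S,3S,4R)-3-bromo-N-methoxy-N,4-dimethyl-4-(triethylsilyloxy)cyclohexane-1-carboxamide
Product: 11 1-[(1S,3S,4R)-3-bromo-4-methyl-4-(triethylsilyloxy)cyclohexyl]ethan-1-one
Conditions: MeMgBr, THF, 0 °C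
Reagents that add atoms: methylmagnesium bromide, C[Mg]Br
Why: Weinreb ketone synthesis, in which the chelated tetrahedral adduct survives until work-up, so only one methyl group is added.

**Step 10**
Reactants: 11 1-[(1S,3S,4R)-3-bromo-4-methyl-4-(triethylsilyloxy)cyclohexyl]ethan-1-one
Product: 12 ethyl (2E)-3-[(1S,3S,4R)-3-bromo-4-methyl-4-(triethylsilyloxy)cyclohexyl]but-2-enoate
Conditions: (EtO)2P(O)CH2CO2Et, NaH, THF, 0 to 40 °C; E/Z separated on SiO2
Reagents that add atoms: triethyl phosphonoacetate, CCOC(=O)CP(=O)(OCC)OCC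
Why: Horner-Wadsworth-Emmons olefination puts the ester trans to the larger ring substituent (E:Z about 6:1), and the weakly basic phosphonate anion barely enolises the ketone.

**Step 11**
Reactants: 12 ethyl (2E)-3-[(1S,3S,4R)-3-bromo-4-methyl-4-(triethylsilyloxy)cyclohexyl]but-2-enoate
Product: 13 (2E)-3-[(1S,3S,4R)-3-bromo-4-methyl-4-(triethylsilyloxy)cyclohexyl]but-2-en-1-ol
Conditions: iBu2AlH (2.2 equiv), CH2Cl2, −78 °C
Reagents that add atoms: none
Why: 1,2-Hydride reduction of the enoate gives the allylic alcohol and leaves the alkyl bromide, silyl ether and alkene geometry intact.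

**Step 12**
Reactants: 13 (2E)-3-[(1S,3S,4R)-3-bromo-4-methyl-4-(triethylsilyloxy)cyclohexyl]but-2-en-1-ol
Product: 14 (2E)-3-[(1S,3S,4R)-3-bromo-4-methyl-4-(triethylsilyloxy)cyclohexyl]but-2-enal
Conditions: MnO2, CH2Cl2, 23 °C
Reagents that add atoms: none
Why: Selective allylic oxidation with MnO2 stops at the enal and does not isomerise the trisubstituted E alkene.

**Step 13**
Reactants: 14 (2E)-3-[(1S,3S,4R)-3-bromo-4-methyl-4-(triethylsilyloxy)cyclohexyl]but-2-enal; 15 6-methylhept-5-en-2-one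
Product: 17 (2E)-2-[(1S,3S,4R)-3-bromo-4-methyl-4-(triethylsilyloxy)cyclohexyl]-4-hydroxy-10-methylundeca-2,9-dien-6-one (both C4 epimers), via lithium enolate 16 (not isolated)
Conditions: 15, LiN(iPr)2, THF, −78 °C; then 14, −78 °C; AcOH quench
Reagents that add atoms: none
Why: Directed crossed aldol addition, in which kinetic deprotonation takes the methyl side of 15 and the non-enolisable enal reacts 1,2 to form the C4–C5 bond; the new carbinol centre is erased in the next step.

**Step 14**
Reactants: 17 (2E)-2-[(1S,3S,4R)-3-bromo-4-methyl-4-(triethylsilyloxy)cyclohexyl]-4-hydroxy-10-methylundeca-2,9-dien-6-one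
Product: 19 (2E,4E)-2-[(1S,3S,4R)-3-bromo-4-methyl-4-(triethylsilyloxy)cyclohexyl]-10-methylundeca-2,4,9-trien-6-one, via allylic mesylate 18 (not isolated)
Conditions: MsCl, Et3N, CH2Cl2, −20 °C; then DBU, 0 to 23 °C
Reagents that add atoms: none
Why: E1cB elimination of the β-mesyloxy ketone completes the aldol condensation and gives the conjugated 4E alkene from either carbinol epimer.

**Step 15**
Reactants: 19 (2E,4E)-2-[(1S,3S,4R)-3-bromo-4-methyl-4-(triethylsilyloxy)cyclohexyl]-10-methylundeca-2,4,9-trien-6-one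
Product: 20 (2E,4E,6S)-2-[(1S,3S,4R)-3-bromo-4-methyl-4-(triethylsilyloxy)cyclohexyl]-6,10-dimethylundeca-2,4,9-trien-6-ol
Conditions: Me2Zn, Ti(OiPr)4, trans-cyclohexane-1,2-diamine bis(2-exo-hydroxybornane-10-sulfonamide) ligand (10 mol %, the antipode of the one that gives (S)-2-phenylbutan-2-ol from PhCOMe and Et2Zn), toluene/hexane, 23 °C
Reagents that add atoms: dimethylzinc, C[Zn]C
Why: Catalytic enantioselective 1,2-alkylation of an alkenyl alkyl ketone, in which the chiral titanium complex delivers methyl to the Re face to set 6S (about 90% selectivity expected), with no conjugate addition and the ring centres too remote to interfere.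

**Step 16**
Reactants: 20 (2E,4E,6S)-2-[(1S,3S,4R)-3-bromo-4-methyl-4-(triethylsilyloxy)cyclohexyl]-6,10-dimethylundeca-2,4,9-trien-6-ol
Product: 21 (2E,4E,6S)-2-[(1S,3S,4R)-3-bromo-4-hydroxy-4-methylcyclohexyl]-6,10-dimethylundeca-2,4,9-trien-6-ol
Conditions: Bu4NF, AcOH (1:1), THF, 0 to 23 °C
Reagents that add atoms: none
Why: Buffered fluoride desilylation avoids acid (which would ionise the dienyl carbinol) and free alkoxide, and a cis-bromohydrin cannot close to an epoxide.

**Compound list**
1 | (S)-cyclohex-3-ene-1-carboxylic acid | OC(=O)[C@H]1CCC=CC1 | starting material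
2 | (1S,4S,5S)-4-bromo-6-oxabicyclo[3.2.1]octan-7-one | O=C1[C@H]2CC[C@H](Br)[C@H](C2)O1 | intermediate
3 | sodium alkoxide of ethyl (1S,3S,4S)-4-bromo-3-hydroxycyclohexane-1-carboxylate | CCOC(=O)[C@H]1CC[C@H](Br)[C@@H]([O-])C1.[Na+] | intermediate
4 | ethyl (1S,3S,6R)-7-oxabicyclo[4.1.0]heptane-3-carboxylate | CCOC(=O)[C@H]1CC[C@H]2O[C@H]2C1 | intermediate
5 | ethyl (1S,3R,4R)-3-bromo-4-hydroxycyclohexane-1-carboxylate | CCOC(=O)[C@H]1CC[C@@H](O)[C@H](Br)C1 | intermediate
6 | ethyl (1S,3R)-3-bromo-4-oxocyclohexane-1-carboxylate | CCOC(=O)[C@H]1CCC(=O)[C@H](Br)C1 | intermediate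
7 | ethyl (1S,3S)-3-bromo-4-oxocyclohexane-1-carboxylate | CCOC(=O)[C@H]1CCC(=O)[C@@H](Br)C1 | intermediate
8 | ethyl (1S,3S,4R)-3-bromo-4-hydroxy-4-methylcyclohexane-1-carboxylate | CCOC(=O)[C@H]1CC[C@@](C)(O)[C@@H](Br)C1 | intermediate
9 | ethyl (1S,3S,4R)-3-bromo-4-methyl-4-(triethylsilyloxy)cyclohexane-1-carboxylate | CCOC(=O)[C@H]1CC[C@@](C)(O[Si](CC)(CC)CC)[C@@H](Br)C1 | intermediate
10 | (1S,3S,4R)-3-bromo-N-methoxy-N,4-dimethyl-4-(triethylsilyloxy)cyclohexane-1-carboxamide | CON(C)C(=O)[C@H]1CC[C@@](C)(O[Si](CC)(CC)CC)[C@@H](Br)C1 | intermediate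
11 | 1-[(1S,3S,4R)-3-bromo-4-methyl-4-(triethylsilyloxy)cyclohexyl]ethan-1-one | CC(=O)[C@H]1CC[C@@](C)(O[Si](CC)(CC)CC)[C@@H](Br)C1 | intermediate
12 | ethyl (2E)-3-[(1S,3S,4R)-3-bromo-4-methyl-4-(triethylsilyloxy)cyclohexyl]but-2-enoate | CCOC(=O)/C=C(\C)[C@H]1CC[C@@](C)(O[Si](CC)(CC)CC)[C@@H](Br)C1 | intermediate
13 | (2E)-3-[(1S,3S,4R)-3-bromo-4-methyl-4-(triethylsilyloxy)cyclohexyl]but-2-en-1-ol | OC/C=C(\C)[C@H]1CC[C@@](C)(O[Si](CC)(CC)CC)[C@@H](Br)C1 | intermediate
14 | (2E)-3-[(1S,3S,4R)-3-bromo-4-methyl-4-(triethylsilyloxy)cyclohexyl]but-2-enal | O=C/C=C(\C)[C@H]1CC[C@@](C)(O[Si](CC)(CC)CC)[C@@H](Br)C1 | intermediate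
15 | 6-methylhept-5-en-2-one | CC(=O)CCC=C(C)C | starting material
16 | lithium 6-methylhepta-1,5-dien-2-olate | [Li+].[O-]C(=C)CCC=C(C)C | intermediate
17 | (2E)-2-[(1S,3S,4R)-3-bromo-4-methyl-4-(triethylsilyloxy)cyclohexyl]-4-hydroxy-10-methylundeca-2,9-dien-6-one (both C4 epimers) | CC(C)=CCCC(=O)CC(O)/C=C(\C)[C@H]1CC[C@@](C)(O[Si](CC)(CC)CC)[C@@H](Br)C1 | intermediate
18 | C4 methanesulfonate of 17 (both C4 epimers) | CC(C)=CCCC(=O)CC(OS(C)(=O)=O)/C=C(\C)[C@H]1CC[C@@](C)(O[Si](CC)(CC)CC)[C@@H](Br)C1 | intermediate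
19 | (2E,4E)-2-[(1S,3S,4R)-3-bromo-4-methyl-4-(triethylsilyloxy)cyclohexyl]-10-methylundeca-2,4,9-trien-6-one | CC(C)=CCCC(=O)/C=C/C=C(\C)[C@H]1CC[C@@](C)(O[Si](CC)(CC)CC)[C@@H](Br)C1 | intermediate
20 | (2E,4E,6S)-2-[(1S,3S,4R)-3-bromo-4-methyl-4-(triethylsilyloxy)cyclohexyl]-6,10-dimethylundeca-2,4,9-trien-6-ol | CC(C)=CCC[C@](C)(O)/C=C/C=C(\C)[C@H]1CC[C@@](C)(O[Si](CC)(CC)CC)[C@@H](Br)C1 | intermediate
21 | (2E,4E,6S)-2-[(1S,3S,4R)-3-bromo-4-hydroxy-4-methylcyclohexyl]-6,10-dimethylundeca-2,4,9-trien-6-ol | CC(C)=CCC[C@](C)(O)/C=C/C=C(\C)[C@H]1CC[C@@](C)(O)[C@@H](Br)C1 | target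

**Step count and risks**
Total step count: 16. Longest linear sequence: 16 (1 to 21; ketone 15 enters at step 13).

The three steps most likely to fail are 5, 10 and 15.

**Step 5.** The equilibrium is only modestly on the side of 7, and 7 may re-epimerise on silica. The fallback replaces thermodynamic control by kinetic protonation. It sets out from 6 (or a 6/7 mixture). Me3SiOTf and Et3N give the bromo silyl enol ether ethyl (1S)-3-bromo-4-(trimethylsilyloxy)cyclohex-3-ene-1-carboxylate F1. Protodesilylation with Et3N·3HF in CH2Cl2 at −78 °C then delivers the proton to C3 along the stereoelectronically preferred axial line, so bromine ends equatorial. The fallback comes back to the route at 7, which is used crude in step 6.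

**Step 10.** The ketone is α-branched and carries a γ-bromide, so slow olefination, E/Z erosion, C1 epimerisation or 1,3-elimination to a bicyclo[3.1.0]hexane are possible. The fallback builds the alkene stereospecifically and sets out from 10.
- Ethyl acetate and LiN(iPr)2 give lithium 1-ethoxyethen-1-olate F2, which acylates on 10 in a Claisen-type condensation. The product is ethyl 3-[(1S,3S,4R)-3-bromo-4-methyl-4-(triethylsilyloxy)cyclohexyl]-3-oxopropanoate F3.
- NaH and ClP(O)(OEt)2 trap the chelated enolate as ethyl (2Z)-3-[(1S,3S,4R)-3-bromo-4-methyl-4-(triethylsilyloxy)cyclohexyl]-3-[(diethoxyphosphoryl)oxy]prop-2-enoate F4.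
- Me2CuLi at −78 to −30 °C replaces the phosphate with retention. The fallback comes back at 12 as the pure E isomer.

**Step 15.** Facial selectivity on a ketone flanked by a dienyl group and a CH2 chain may be too low, and the C6 epimers would be hard to separate. The fallback changes which C–C bond creates the stereocentre and sets out from 14.
- Aldol condensation of 14 with acetone (dilute aq NaOH, acetone, 23 °C) gives (3E,5E)-6-[(1S,3S,4R)-3-bromo-4-methyl-4-(triethylsilyloxy)cyclohexyl]hepta-3,5-dien-2-one F5. This is a methyl alkenyl ketone, the best substrate class for the catalyst.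
- 5-Bromo-2-methylpent-2-ene and Mg give (4-methylpent-3-en-1-yl)magnesium bromide F6, and ZnCl2 converts it into bis(4-methylpent-3-en-1-yl)zinc F7.
- F7 is added to F5 with Ti(OiPr)4 and the antipodal ligand, because Si-face attack is now required. The fallback comes back at 20.

**Further compounds**
F1 | step 5 | ethyl (1S)-3-bromo-4-(trimethylsilyloxy)cyclohex-3-ene-1-carboxylate | CCOC(=O)[C@H]1CCC(O[Si](C)(C)C)=C(Br)C1
F2 | step 10 | lithium 1-ethoxyethen-1-olate | [Li+].[O-]C(=C)OCC
F3 | step 10 | ethyl 3-[(1S,3S,4R)-3-bromo-4-methyl-4-(triethylsilyloxy)cyclohexyl]-3-oxopropanoate | CCOC(=O)CC(=O)[C@H]1CC[C@@](C)(O[Si](CC)(CC)CC)[C@@H](Br)C1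
F4 | step 10 | ethyl (2Z)-3-[(1S,3S,4R)-3-bromo-4-methyl-4-(triethylsilyloxy)cyclohexyl]-3-[(diethoxyphosphoryl)oxy]prop-2-enoate | CCOC(=O)/C=C(\OP(=O)(OCC)OCC)[C@H]1CC[C@@](C)(O[Si](CC)(CC)CC)[C@@H](Br)C1
F5 | step 15 | (3E,5E)-6-[(1S,3S,4R)-3-bromo-4-methyl-4-(triethylsilyloxy)cyclohexyl]hepta-3,5-dien-2-one | CC(=O)/C=C/C=C(\C)[C@H]1CC[C@@](C)(O[Si](CC)(CC)CC)[C@@H](Br)C1
F6 | step 15 | (4-methylpent-3-en-1-yl)magnesium bromide | CC(C)=CCC[Mg]Br
F7 | step 15 | bis(4-methylpent-3-en-1-yl)zinc | CC(C)=CCC[Zn]CCC=C(C)C
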